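**Retrosynthetic overview**
1. Target 13 ⇐ hydrogenolysis of tri‑O‑benzyl lactone 12 ⇐ lactol 11 ⇐ aldehyde from alkenyl boronate 9, itself made by cross‑metathesis truncation of the propenyl group of 7.
2. C4–C4a bond and the C4 stereocentre ⇐ aromatic Claisen [3,3] shift of aryl (R)‑1‑methyl‑3‑phenylallyl ether 5, with 1,3‑chirality transfer from the C–O centre to the new C–C centre.
3. Ether 5 ⇐ Mitsunobu inversion of tri‑O‑benzylphloretin 3 with (S,E)‑4‑phenylbut‑3‑en‑2‑ol 4; 3 ⇐ phloretin 1 + benzyl bromide 2.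
4. The 8‑acyl (not 6‑acyl) pattern is fixed because the allyl unit sits on the only free, ketone‑chelated OH, which is returned by the rearrangement for ring closure.
5. Ring order: both benzene rings are bought in phloretin; the only ring made is the pyranone ring (lactol, then lactone).

Assumption: the target is the (4R) enantiomer (read from the SMILES), and enantiopure (S,E)‑4‑phenylbut‑3‑en‑2‑ol is taken as a catalogue chemical.

**Step 1**
Reactants: 1 phloretin; 2 benzyl bromide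
Product: 3 1-[2,4-bis(benzyloxy)-6-hydroxyphenyl]-3-[4-(benzyloxy)phenyl]propan-1-one
Conditions: BnBr (3.1 equiv), K2CO3 (3.5 equiv), DMF, rt
Reagents that add atoms: benzyl bromide (2), BrCc1ccccc1
Why: Williamson etherification takes the 4'-OH, the B‑ring OH and one ortho OH, while the last ortho OH stays free because it is strongly hydrogen‑bonded to the ketone.

**Step 2**
Reactants: 3 tri‑O‑benzylphloretin; 4 (S,E)-4-phenylbut-3-en-2-ol
Product: 5 1-[2,4-bis(benzyloxy)-6-{[(2R,3E)-4-phenylbut-3-en-2-yl]oxy}phenyl]-3-[4-(benzyloxy)phenyl]propan-1-one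
Conditions: PPh3, DIAD (slow addition), toluene, 0 °C → rt
Reagents that add atoms: (S,E)-4-phenylbut-3-en-2-ol (4), C[C@H](O)/C=C/c1ccccc1
Why: Mitsunobu reaction in which the only free phenol displaces the oxyphosphonium of 4 by SN2 with inversion, so the bought (S) carbinol becomes the (R) aryl ether.

**Step 3**
Reactants: 5 aryl (R)-1-methyl-3-phenylallyl ether
Product: 7 1-{4,6-bis(benzyloxy)-2-hydroxy-3-[(1R,2E)-1-phenylbut-2-en-1-yl]phenyl}-3-[4-(benzyloxy)phenyl]propan-1-one, via ortho-dienone 6 (not isolated)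
Conditions: PhNEt2 (degassed), 160 °C, sealed tube
Reagents that add atoms: none
Why: Aromatic Claisen rearrangement, a suprafacial [3,3] shift through a chair transition state with the methyl group pseudo‑equatorial, delivers the phenyl‑bearing allyl terminus to the only free ortho carbon on the face the C–O bond leaves from, so the (R) C–O centre is converted into the (R) diarylmethine centre with an E‑propenyl group, and dienone 6 enolises to the chelated phenol.

**Step 4**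
Reactants: 7 Claisen phenol; 8 vinylboronic acid pinacol ester
Product: 9 1-{4,6-bis(benzyloxy)-2-hydroxy-3-[(1R,2E)-1-phenyl-3-(4,4,5,5-tetramethyl-1,3,2-dioxaborolan-2-yl)prop-2-en-1-yl]phenyl}-3-[4-(benzyloxy)phenyl]propan-1-one
Conditions: Hoveyda–Grubbs II (5–10 mol%), 8 (3 equiv), 1,4-benzoquinone (10 mol%), CH2Cl2, 40 °C
Reagents that add atoms: vinylboronic acid pinacol ester (8), C=CB1OC(C)(C)C(C)(C)O1
Why: Olefin cross‑metathesis exchanges the CH–CH3 terminus for CH–Bpin with loss of propene, and the stereocentre is not part of the alkene (benzoquinone suppresses Ru–H double‑bond migration into conjugation).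

**Step 5**
Reactants: 9 alkenyl boronate
Product: 11 (4R)-5,7-bis(benzyloxy)-8-{3-[4-(benzyloxy)phenyl]propanoyl}-4-phenylchroman-2-ol (lactol; both C2 epimers), via hydroxy-aldehyde 10 (not isolated)
Conditions: NaBO3·4H2O (3 equiv), THF/H2O 1:1, rt
Reagents that add atoms: sodium perborate, [Na+].[Na+].O[B-]1(O)OO[B-](O)(O)OO1
Why: Perborate oxidation of the C–B bond (1,2‑migration from boron to oxygen) gives the enol and hence aldehyde 10, which the neighbouring free phenol traps as the six‑membered lactol without touching C4.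

**Step 6**
Reactants: 11 lactol
Product: 12 (4R)-5,7-bis(benzyloxy)-8-{3-[4-(benzyloxy)phenyl]propanoyl}-4-phenylchroman-2-one
Conditions: PhI(OAc)2 (1.3 equiv), TEMPO (10 mol%), CH2Cl2, rt
Reagents that add atoms: none
Why: Oxoammonium (TEMPO/BAIB) oxidation of the hemiacetal C–H gives the lactone under near‑neutral conditions that leave the benzyl ethers, the ketone and the β‑stereocentre alone.

**Step 7**
Reactants: 12 tri‑O‑benzyl lactone
Product: 13 (4R)-5,7-dihydroxy-8-[3-(4-hydroxyphenyl)propanoyl]-4-phenylchroman-2-one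
Conditions: H2 (1 atm), 10% Pd/C, EtOAc, rt
Reagents that add atoms: none
Why: Catalytic hydrogenolysis cleaves the three benzyl ethers in a neutral aprotic medium, which avoids lactone opening or acyl shift to the new 5‑OH, and C4 carries no C–heteroatom bond that could be cleaved.

**Compound list**
1 | phloretin | O=C(CCc1ccc(O)cc1)c1c(O)cc(O)cc1O | starting material
2 | benzyl bromide | BrCc1ccccc1 | starting material
3 | 1-[2,4-bis(benzyloxy)-6-hydroxyphenyl]-3-[4-(benzyloxy)phenyl]propan-1-one (4,4',6'-tri-O-benzylphloretin) | O=C(CCc1ccc(OCc2ccccc2)cc1)c1c(O)cc(OCc2ccccc2)cc1OCc1ccccc1 | intermediate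
4 | (S,E)-4-phenylbut-3-en-2-ol | C[C@H](O)/C=C/c1ccccc1 | starting material
5 | 1-[2,4-bis(benzyloxy)-6-{[(2R,3E)-4-phenylbut-3-en-2-yl]oxy}phenyl]-3-[4-(benzyloxy)phenyl]propan-1-one | C[C@@H](Oc1cc(OCc2ccccc2)cc(OCc2ccccc2)c1C(=O)CCc1ccc(OCc2ccccc2)cc1)/C=C/c1ccccc1 | intermediate
6 | (6S)-3,5-bis(benzyloxy)-2-{3-[4-(benzyloxy)phenyl]propanoyl}-6-[(1S,2E)-1-phenylbut-2-en-1-yl]cyclohexa-2,4-dien-1-one (ortho-dienone from the chair transition state; side-chain carbon has the same spatial arrangement as in 7, the descriptor changes only through CIP ranking) | O=C1C(C(=O)CCc2ccc(OCc3ccccc3)cc2)=C(OCc2ccccc2)C=C(OCc2ccccc2)[C@@H]1[C@@H](c1ccccc1)/C=C/C | intermediate (not isolated)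
7 | 1-{4,6-bis(benzyloxy)-2-hydroxy-3-[(1R,2E)-1-phenylbut-2-en-1-yl]phenyl}-3-[4-(benzyloxy)phenyl]propan-1-one | C/C=C/[C@H](c1ccccc1)c1c(O)c(C(=O)CCc2ccc(OCc3ccccc3)cc2)c(OCc2ccccc2)cc1OCc1ccccc1 | intermediate
8 | vinylboronic acid pinacol ester (4,4,5,5-tetramethyl-2-vinyl-1,3,2-dioxaborolane) | C=CB1OC(C)(C)C(C)(C)O1 | starting material
9 | 1-{4,6-bis(benzyloxy)-2-hydroxy-3-[(1R,2E)-1-phenyl-3-(4,4,5,5-tetramethyl-1,3,2-dioxaborolan-2-yl)prop-2-en-1-yl]phenyl}-3-[4-(benzyloxy)phenyl]propan-1-one | CC1(C)OB(/C=C/[C@H](c2ccccc2)c2c(O)c(C(=O)CCc3ccc(OCc4ccccc4)cc3)c(OCc3ccccc3)cc2OCc2ccccc2)OC1(C)C | intermediate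
10 | (3R)-3-{4,6-bis(benzyloxy)-3-[3-(4-(benzyloxy)phenyl)propanoyl]-2-hydroxyphenyl}-3-phenylpropanal | O=CC[C@H](c1ccccc1)c1c(O)c(C(=O)CCc2ccc(OCc3ccccc3)cc2)c(OCc2ccccc2)cc1OCc1ccccc1 | intermediate (not isolated)
11 | (4R)-5,7-bis(benzyloxy)-8-{3-[4-(benzyloxy)phenyl]propanoyl}-4-phenylchroman-2-ol (mixture of C2 epimers) | OC1C[C@H](c2ccccc2)c2c(OCc3ccccc3)cc(OCc3ccccc3)c(C(=O)CCc3ccc(OCc4ccccc4)cc3)c2O1 | intermediate
12 | (4R)-5,7-bis(benzyloxy)-8-{3-[4-(benzyloxy)phenyl]propanoyl}-4-phenylchroman-2-one | O=C1C[C@H](c2ccccc2)c2c(OCc3ccccc3)cc(OCc3ccccc3)c(C(=O)CCc3ccc(OCc4ccccc4)cc3)c2O1 | intermediate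
13 | (4R)-5,7-dihydroxy-8-[3-(4-hydroxyphenyl)propanoyl]-4-phenylchroman-2-one | O=C1C[C@H](c2ccccc2)c2c(O)cc(O)c(C(=O)CCc3ccc(O)cc3)c2O1 | target

**Totals**
Total steps: 7. Longest linear sequence: 7 (from phloretin 1).

**Three steps most likely to fail, each with a fallback**

Step 2 (Mitsunobu). The activated form of 4 is a secondary cinnamyl‑type system that can ionise, react SN2′ or eliminate to 1‑phenylbutadiene, and the chelated phenol is a sluggish nucleophile. Any of these lowers yield or ee. The fallback sets out from 3. It uses the far less ionisable (S)-but-3-en-2-ol (C[C@H](O)C=C) in the Mitsunobu reaction to give 1-[2,4-bis(benzyloxy)-6-{[(2R)-but-3-en-2-yl]oxy}phenyl]-3-[4-(benzyloxy)phenyl]propan-1-one F1. The phenyl group is then installed by E‑selective cross‑metathesis with styrene (C=Cc1ccccc1; Hoveyda–Grubbs II, CH2Cl2, 40 °C), which comes back to the route at 5.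

Step 3 (Claisen rearrangement). C–O heterolysis to an ion pair would erode the chirality transfer. Attack at the acyl‑bearing ortho carbon followed by para migration, or thermal cyclisation of the product phenol onto the alkene, would cost material. The fallback sets out from 4 and moves the etherification/rearrangement pair to C2‑symmetric 3,5-bis(benzyloxy)phenol (Oc1cc(OCc2ccccc2)cc(OCc2ccccc2)c1), which has no acyl neighbour and two equivalent ortho carbons. Mitsunobu coupling gives 1,3-bis(benzyloxy)-5-{[(2R,3E)-4-phenylbut-3-en-2-yl]oxy}benzene F2. The [3,3] shift gives 3,5-bis(benzyloxy)-2-[(1R,2E)-1-phenylbut-2-en-1-yl]phenol F3. Magnesium‑mediated ortho‑formylation (MgCl2, Et3N, paraformaldehyde, MeCN, reflux) gives 4,6-bis(benzyloxy)-2-hydroxy-3-[(1R,2E)-1-phenylbut-2-en-1-yl]benzaldehyde F4. Addition of 2-[4-(benzyloxy)phenyl]ethylmagnesium bromide (Br[Mg]CCc1ccc(OCc2ccccc2)cc1, 2.2 equiv, THF, 0 °C) gives the carbinol 1-{4,6-bis(benzyloxy)-2-hydroxy-3-[(1R,2E)-1-phenylbut-2-en-1-yl]phenyl}-3-[4-(benzyloxy)phenyl]propan-1-ol F5. Oxidation of this benzylic alcohol with MnO2 (CH2Cl2, rt) comes back to the route at 7.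

Step 4 (cross‑metathesis). The internal alkene carries a bulky diarylmethyl group and the boronate partner is sluggish. Ru–H isomerisation into conjugation would destroy C4. The fallback sets out from 7. Ethenolysis (ethene 1–5 bar, Hoveyda–Grubbs II, toluene, 40 °C) gives 1-{4,6-bis(benzyloxy)-2-hydroxy-3-[(1R)-1-phenylprop-2-en-1-yl]phenyl}-3-[4-(benzyloxy)phenyl]propan-1-one F6. Iridium‑catalysed anti‑Markovnikov hydroboration with pinacolborane ([Ir(cod)Cl]2/dppm, CH2Cl2, rt), which spares the ketone, gives 1-{4,6-bis(benzyloxy)-2-hydroxy-3-[(1R)-1-phenyl-3-(4,4,5,5-tetramethyl-1,3,2-dioxaborolan-2-yl)propyl]phenyl}-3-[4-(benzyloxy)phenyl]propan-1-one F7. Perborate oxidation gives 1-{4,6-bis(benzyloxy)-2-hydroxy-3-[(1R)-3-hydroxy-1-phenylpropyl]phenyl}-3-[4-(benzyloxy)phenyl]propan-1-one F8. Parikh–Doering oxidation (SO3·pyridine, DMSO, i‑Pr2NEt) of the primary alcohol gives aldehyde 10, which closes and comes back to the route at lactol 11.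

**Further compounds**
F1 | step 2 | 1-[2,4-bis(benzyloxy)-6-{[(2R)-but-3-en-2-yl]oxy}phenyl]-3-[4-(benzyloxy)phenyl]propan-1-one | C[C@@H](Oc1cc(OCc2ccccc2)cc(OCc2ccccc2)c1C(=O)CCc1ccc(OCc2ccccc2)cc1)C=C
F2 | step 3 | 1,3-bis(benzyloxy)-5-{[(2R,3E)-4-phenylbut-3-en-2-yl]oxy}benzene | C[C@@H](Oc1cc(OCc2ccccc2)cc(OCc2ccccc2)c1)/C=C/c1ccccc1
F3 | step 3 | 3,5-bis(benzyloxy)-2-[(1R,2E)-1-phenylbut-2-en-1-yl]phenol | C/C=C/[C@H](c1ccccc1)c1c(O)cc(OCc2ccccc2)cc1OCc1ccccc1
F4 | step 3 | 4,6-bis(benzyloxy)-2-hydroxy-3-[(1R,2E)-1-phenylbut-2-en-1-yl]benzaldehyde | C/C=C/[C@H](c1ccccc1)c1c(O)c(C=O)c(OCc2ccccc2)cc1OCc1ccccc1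
F5 | step 3 | 1-{4,6-bis(benzyloxy)-2-hydroxy-3-[(1R,2E)-1-phenylbut-2-en-1-yl]phenyl}-3-[4-(benzyloxy)phenyl]propan-1-ol (both carbinol epimers) | C/C=C/[C@H](c1ccccc1)c1c(O)c(C(O)CCc2ccc(OCc3ccccc3)cc2)c(OCc2ccccc2)cc1OCc1ccccc1
F6 | step 4 | 1-{4,6-bis(benzyloxy)-2-hydroxy-3-[(1R)-1-phenylprop-2-en-1-yl]phenyl}-3-[4-(benzyloxy)phenyl]propan-1-one | C=C[C@H](c1ccccc1)c1c(O)c(C(=O)CCc2ccc(OCc3ccccc3)cc2)c(OCc2ccccc2)cc1OCc1ccccc1
F7 | step 4 | 1-{4,6-bis(benzyloxy)-2-hydroxy-3-[(1R)-1-phenyl-3-(4,4,5,5-tetramethyl-1,3,2-dioxaborolan-2-yl)propyl]phenyl}-3-[4-(benzyloxy)phenyl]propan-1-one | CC1(C)OB(CC[C@H](c2ccccc2)c2c(O)c(C(=O)CCc3ccc(OCc4ccccc4)cc3)c(OCc3ccccc3)cc2OCc2ccccc2)OC1(C)C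
F8 | step 4 | 1-{4,6-bis(benzyloxy)-2-hydroxy-3-[(1R)-3-hydroxy-1-phenylpropyl]phenyl}-3-[4-(benzyloxy)phenyl]propan-1-one | OCC[C@H](c1ccccc1)c1c(O)c(C(=O)CCc2ccc(OCc3ccccc3)cc2)c(OCc2ccccc2)cc1OCc1ccccc1
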